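**Overview**

Retrosynthesis: ring A is opened at C4a–C5 (a ketene carbon on the pyranone α-carbon), ring C at O1–C8a, then the open chain is cut at C4–C4a, C8–CH2(prenyl), C8–C8a and C2–C3, and last the aryl O–prenyl bond.
Forward: ring B is bought; the chain is joined in the order C2–C3 (acetate aldol), C8a–C8 (γ-acetylation of a dioxinone), C8–prenyl (alkylation), C4–C4a (Claisen acylation); ring C then closes by O1–C8a cyclodehydration and ring A closes last.
Enabling feature: ring A is a phloroglucinol, so C5–C6–C7–C8 is a β-polycarbonyl strand hung between C8a and C4a of ring C (O1, C2, C3, C4, C4a, C8a) when that ring is a 2-aryl-2,3-dihydropyran-4-one. There C4a is the nucleophilic α-carbon of a vinylogous ester, six atoms from the ketene carbon C5, and the prenyl group rides on the sp3 carbon C8 next to C8a.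
Stereochemistry: C2 (S) is the only stereocenter; it is set by a catalyst-controlled Mukaiyama acetate aldol, its C–O bond is never broken, and only neutral or weakly acidic conditions follow.

Key step: step 9

Remark: chain atoms carry flavanone numbers (O1, C2, C3, C4, C4a, C5 to C8, C8a) from the first step on, prenyl means 3-methylbut-2-en-1-yl, and compounds 12 to 18 are carried as mixtures at C8, a center that ends as an aromatic carbon.

**Route**

Step 1
Reactants: 1 4-hydroxybenzaldehyde; 2 prenyl bromide (1-bromo-3-methylbut-2-ene)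
Product: 3 4-(prenyloxy)benzaldehyde
Conditions: K2CO3, acetone, reflux
Reagents that add atoms: none
Why: Williamson ether synthesis, in which the phenoxide of 1 (acidified by the para-formyl group) displaces the primary allylic bromide by SN2 and O-alkylation is expected to dominate with carbonate in a polar aprotic solvent.

Step 2
Reactants: 3 4-(prenyloxy)benzaldehyde; 4 methyl acetate TBS ketene acetal (tert-butyl[(1-methoxyethenyl)oxy]dimethylsilane)
Product: 6 methyl (3S)-3-hydroxy-3-[4-(prenyloxy)phenyl]propanoate, via trichlorosilyl aldolate 5 (not isolated)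
Conditions: SiCl4 (1.1 equiv), (S,S)-bisphosphoramide (CH2)5[N(Me)P(O)(NMe)2(C20H12)]2 (5 mol %; C20H12 = 1,1'-binaphthalene-2,2'-diyl), CH2Cl2, −78 °C; then sat. aq. NaHCO3, 0 °C
Reagents that add atoms: none
Why: Catalytic enantioselective Mukaiyama acetate aldol by Lewis-base activation of SiCl4, in which the phosphoramide-bound trichlorosilyl cation binds the aldehyde, the ketene acetal attacks through an open transition state with loss of its silyl group as the chloride, and the catalyst antipode that leaves the Si face of the aldehyde open (expected to be the (S,S)-form, to be confirmed by Mosher ester analysis and exchanged for its mirror image if the sense proves opposite) sets C2 as (S); bicarbonate then hydrolyses the silicon-bound aldolate 5 without harming the prenyl ether.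

Step 3
Reactants: 6 methyl (3S)-3-hydroxy-3-[4-(prenyloxy)phenyl]propanoate
Product: 7 methyl (3S)-3-[(tert-butyldimethylsilyl)oxy]-3-[4-(prenyloxy)phenyl]propanoate
Conditions: TBSCl, imidazole, DMF, rt
Reagents that add atoms: tert-butyldimethylsilyl chloride, CC(C)(C)[Si](C)(C)Cl
Why: Standard imidazole-mediated silylation of a secondary benzylic alcohol, giving a silyl ether robust enough for the Grignard-mediated amidation and the strongly basic Claisen step while leaving the stereocenter untouched.

Step 4
Reactants: 7 methyl (3S)-3-[(tert-butyldimethylsilyl)oxy]-3-[4-(prenyloxy)phenyl]propanoate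
Product: 8 (3S)-3-[(tert-butyldimethylsilyl)oxy]-N-methoxy-N-methyl-3-[4-(prenyloxy)phenyl]propanamide
Conditions: MeNHOMe·HCl, iPrMgCl, THF, −20 to 0 °C; aq. NH4Cl
Reagents that add atoms: N,O-dimethylhydroxylamine hydrochloride, CNOC.Cl
Why: Direct ester-to-Weinreb-amide conversion by the chloromagnesium amide of N,O-dimethylhydroxylamine, which at low temperature adds to the ester faster than it enolizes it, so that β-elimination of the silyloxy group is not expected and C2 is retained.

Step 5
Reactants: 9 2,2,6-trimethyl-4H-1,3-dioxin-4-one; 10 acetyl chloride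
Product: 11 2,2-dimethyl-6-(2-oxopropyl)-4H-1,3-dioxin-4-one
Conditions: LiN(SiMe3)2 (2.1 equiv), THF, −78 °C; then 10, −78 °C; 1 M aq. HCl
Reagents that add atoms: none
Why: γ-Selective C-acylation of the lithium dienolate of the dioxinone (a vinylogous Claisen acylation), in which the second equivalent of base takes up the more acidic keto-dioxinone product so that it does not quench unreacted dienolate.

Step 6
Reactants: 11 2,2-dimethyl-6-(2-oxopropyl)-4H-1,3-dioxin-4-one; 2 prenyl bromide
Product: 12 2,2-dimethyl-6-(6-methyl-2-oxohept-5-en-3-yl)-4H-1,3-dioxin-4-one (racemic)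
Conditions: K2CO3 (1.1 equiv), 2 (1.0 equiv), acetone, rt
Reagents that add atoms: none
Why: C-Alkylation of an active methylene compound, in which the CH2 flanked by the ketone and the vinylogous ester of the dioxinone gives a soft delocalized potassium enolate that should attack the allylic bromide at carbon by SN2, with one equivalent of bromide and the lower acidity of the tertiary product limiting double alkylation; the new center (C8) is racemic, which is immaterial.

Step 7
Reactants: 12 2,2-dimethyl-6-(6-methyl-2-oxohept-5-en-3-yl)-4H-1,3-dioxin-4-one; 8 (3S)-3-[(tert-butyldimethylsilyl)oxy]-N-methoxy-N-methyl-3-[4-(prenyloxy)phenyl]propanamide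
Product: 13 6-[(10S)-10-[(tert-butyldimethylsilyl)oxy]-2-methyl-6,8-dioxo-10-[4-(prenyloxy)phenyl]dec-2-en-5-yl]-2,2-dimethyl-4H-1,3-dioxin-4-one
Conditions: LiN(iPr)2 (2 equiv per 12; 12 in 2.5-fold excess over 8), THF, −78 to −40 °C; then 8, −78 °C; AcOH, −78 °C
Reagents that add atoms: none
Why: Claisen-type acylation of a 1,3-dicarbonyl dianion, in which the second deprotonation of 12 occurs at the terminal methyl (the future C4a), this more reactive carbon adds to the Weinreb amide to give a chelated tetrahedral adduct that collapses only on quench, and the cold acidic quench without amine base avoids the base-triggered aldol aromatization typical of diketo-dioxinones; C2 is not touched.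

Step 8
Reactants: 13 6-[(10S)-10-[(tert-butyldimethylsilyl)oxy]-2-methyl-6,8-dioxo-10-[4-(prenyloxy)phenyl]dec-2-en-5-yl]-2,2-dimethyl-4H-1,3-dioxin-4-one
Product: 15 (2S)-6-[1-(2,2-dimethyl-4-oxo-4H-1,3-dioxin-6-yl)-4-methylpent-3-en-1-yl]-2-[4-(prenyloxy)phenyl]-2,3-dihydro-4H-pyran-4-one, via hydroxy diketo-dioxinone 14 (not isolated)
Conditions: 48% aq. HF, MeCN, 0 °C to rt; then pyridinium p-toluenesulfonate (cat.), 4 Å molecular sieves, CH2Cl2, rt
Reagents that add atoms: none
Why: Desilylation followed by acid-catalysed cyclodehydration of a δ-hydroxy-β-diketone, the standard entry to 2,3-dihydro-4H-pyran-4-ones, in which the freed C2 hydroxyl can form a six-membered hemiketal only with the C8a carbonyl and loses water to the vinylogous ester, the C2–O bond is never broken so (S) is retained, and the weak acids used should spare the dioxinone, the prenyl ether and the electron-rich benzylic carbinol.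

Step 9
Reactants: 15 (2S)-6-[1-(2,2-dimethyl-4-oxo-4H-1,3-dioxin-6-yl)-4-methylpent-3-en-1-yl]-2-[4-(prenyloxy)phenyl]-2,3-dihydro-4H-pyran-4-one
Product: 19 (2S)-5,7-dihydroxy-8-prenyl-2-[4-(prenyloxy)phenyl]chroman-4-one (the target), via acylketene 16 (not isolated), via dienylketene enol 17 (not isolated), via cyclohexadienone 18 (not isolated)
Conditions: slow addition of 15 to toluene (final 0.005 M), 110 °C, argon
Reagents that add atoms: none
Why: Proposed new method: at 110 °C the dioxinone of 15 should undergo retro-[4+2] loss of acetone to acylketene 16, whose C7 ketone enolizes toward the doubly activated C8–H to give dienylketene 17 (C4a=C8a–C8=C7(OH)–C6H=C5=O), and a thermal disrotatory 6π-electrocyclization, equally a six-membered C-acylation of the vinylogous-ester α-carbon C4a by the ketene carbon C5, forms the C4a–C5 bond of cyclohexadienone 18, which tautomerizes irreversibly to phenol 19. The closest known reaction types are the thermal dioxinone-to-acylketene fragmentation with intramolecular trapping, the dienylketene 6π ring closure that ends the Danheiser benzannulation and the biomimetic aromatization of diketo-dioxinones to resorcylates; new here is carbon (Claisen-mode) trapping by a pyranone enol-ether carbon to give a phloroglucinol. Ring A (C4a, C5, C6, C7, C8, C8a) is the only ring closed, by a 6π electrocyclic carbocyclization onto the existing ring C, driven by aromatization. No lasting stereocenter is created, since C4a of 18 and C8 end as aromatic carbons, and C2 is kept because the medium is neutral and aprotic, so the ring opening that racemizes flavanones under base is not available. The step needs intramolecular C-acylation at C4a to outrun ketene dimerization, O-acylation of product phenols and [2+2] addition to the prenyl alkenes; slow addition at high dilution, the six-atom reach from C4a to C5, the donor push of O1 and of the C7 enol on C4a, and the absence of any oxygen nucleophile within five- or six-membered reach (O1 is an ether, the C4 oxygen would need an eight-membered ring) should secure this. Regiochemistry is fixed by construction, because the prenyl-bearing carbon is already bonded to C8a, so only the 8-prenyl isomer can arise and both phenols emerge free.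

**Compound list**

1 | 4-hydroxybenzaldehyde | O=Cc1ccc(O)cc1 | starting material
2 | prenyl bromide (1-bromo-3-methylbut-2-ene) | CC(C)=CCBr | starting material
3 | 4-[(3-methylbut-2-en-1-yl)oxy]benzaldehyde | CC(C)=CCOc1ccc(C=O)cc1 | intermediate
4 | tert-butyl[(1-methoxyethenyl)oxy]dimethylsilane (methyl acetate TBS ketene acetal) | C=C(OC)O[Si](C)(C)C(C)(C)C | starting material
5 | methyl (3S)-3-[4-(prenyloxy)phenyl]-3-[(trichlorosilyl)oxy]propanoate (formed in the flask) | CC(C)=CCOc1ccc([C@@H](O[Si](Cl)(Cl)Cl)CC(=O)OC)cc1 | intermediate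
6 | methyl (3S)-3-hydroxy-3-[4-(prenyloxy)phenyl]propanoate | CC(C)=CCOc1ccc([C@@H](O)CC(=O)OC)cc1 | intermediate
7 | methyl (3S)-3-[(tert-butyldimethylsilyl)oxy]-3-[4-(prenyloxy)phenyl]propanoate | CC(C)=CCOc1ccc([C@@H](O[Si](C)(C)C(C)(C)C)CC(=O)OC)cc1 | intermediate
8 | (3S)-3-[(tert-butyldimethylsilyl)oxy]-N-methoxy-N-methyl-3-[4-(prenyloxy)phenyl]propanamide | CC(C)=CCOc1ccc([C@@H](O[Si](C)(C)C(C)(C)C)CC(=O)N(C)OC)cc1 | intermediate
9 | 2,2,6-trimethyl-4H-1,3-dioxin-4-one | CC1=CC(=O)OC(C)(C)O1 | starting material
10 | acetyl chloride | CC(Cl)=O | starting material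
11 | 2,2-dimethyl-6-(2-oxopropyl)-4H-1,3-dioxin-4-one | CC(=O)CC1=CC(=O)OC(C)(C)O1 | intermediate
12 | 2,2-dimethyl-6-(6-methyl-2-oxohept-5-en-3-yl)-4H-1,3-dioxin-4-one (racemic) | CC(=O)C(CC=C(C)C)C1=CC(=O)OC(C)(C)O1 | intermediate
13 | 6-[(10S)-10-[(tert-butyldimethylsilyl)oxy]-2-methyl-6,8-dioxo-10-[4-(prenyloxy)phenyl]dec-2-en-5-yl]-2,2-dimethyl-4H-1,3-dioxin-4-one (mixture at C8) | CC(C)=CCOc1ccc([C@@H](O[Si](C)(C)C(C)(C)C)CC(=O)CC(=O)C(CC=C(C)C)C2=CC(=O)OC(C)(C)O2)cc1 | intermediate
14 | 6-[(10S)-10-hydroxy-2-methyl-6,8-dioxo-10-[4-(prenyloxy)phenyl]dec-2-en-5-yl]-2,2-dimethyl-4H-1,3-dioxin-4-one (formed in the flask, in equilibrium with its cyclic hemiketal) | CC(C)=CCOc1ccc([C@@H](O)CC(=O)CC(=O)C(CC=C(C)C)C2=CC(=O)OC(C)(C)O2)cc1 | intermediate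
15 | (2S)-6-[1-(2,2-dimethyl-4-oxo-4H-1,3-dioxin-6-yl)-4-methylpent-3-en-1-yl]-2-[4-(prenyloxy)phenyl]-2,3-dihydro-4H-pyran-4-one (mixture at C8) | CC(C)=CCOc1ccc([C@@H]2CC(=O)C=C(C(CC=C(C)C)C3=CC(=O)OC(C)(C)O3)O2)cc1 | intermediate
16 | (2S)-6-(7-methyl-1,3-dioxoocta-1,6-dien-4-yl)-2-[4-(prenyloxy)phenyl]-2,3-dihydro-4H-pyran-4-one (acylketene, formed in the flask) | CC(C)=CCOc1ccc([C@@H]2CC(=O)C=C(C(CC=C(C)C)C(=O)C=C=O)O2)cc1 | intermediate
17 | (2S)-6-[(3E)-3-hydroxy-7-methyl-1-oxoocta-1,3,6-trien-4-yl]-2-[4-(prenyloxy)phenyl]-2,3-dihydro-4H-pyran-4-one (dienylketene enol, formed in the flask) | CC(C)=CCOc1ccc([C@@H]2CC(=O)C=C(/C(CC=C(C)C)=C(/O)C=C=O)O2)cc1 | intermediate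
18 | (2S)-7-hydroxy-8-prenyl-2-[4-(prenyloxy)phenyl]-2,3-dihydro-4H-chromene-4,5(4aH)-dione (cyclohexadienone, formed in the flask, mixture at C4a) | CC(C)=CCOc1ccc([C@@H]2CC(=O)C3C(=O)C=C(O)C(CC=C(C)C)=C3O2)cc1 | intermediate
19 | (2S)-5,7-dihydroxy-8-(3-methylbut-2-en-1-yl)-2-{4-[(3-methylbut-2-en-1-yl)oxy]phenyl}-2,3-dihydro-4H-chromen-4-one | CC(C)=CCOc1ccc([C@@H]2CC(=O)c3c(O)cc(O)c(CC=C(C)C)c3O2)cc1 | target

**Count**

Total steps: 9 (the compounds formed in the flask, 5, 14, 16, 17 and 18, are not counted as steps).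
Longest linear sequence: 7 steps (steps 1, 2, 3, 4, 7, 8, 9, from 4-hydroxybenzaldehyde); the dioxinone branch (steps 5 and 6) joins at step 7.

**Steps most likely to fail**

Step 9 (the proposed new method). The acylketene may be consumed by dimerization, by [2+2] or ene reaction with a prenyl double bond or by oligomerization before the dienylketene folds, so that ring A does not close. The fallback uses known flavanone chemistry, sets out from 3 (with 2) and returns at 19. Commercial 2,4,6-trihydroxyacetophenone is C-prenylated with 2 (DBU, THF) to give 1-[2,4,6-trihydroxy-3-(3-methylbut-2-en-1-yl)phenyl]ethan-1-one F1. The 4- and 6-hydroxyls are protected (MOMCl, iPr2NEt, CH2Cl2) to give 1-[2-hydroxy-4,6-bis(methoxymethoxy)-3-(3-methylbut-2-en-1-yl)phenyl]ethan-1-one F2; the hydrogen-bonded hydroxyl between acetyl and prenyl is expected to stay free, and this regiochemistry would be checked by NMR. Claisen–Schmidt condensation with 3 (KOH, EtOH/H2O, rt) gives (E)-1-[2-hydroxy-4,6-bis(methoxymethoxy)-3-prenylphenyl]-3-[4-(prenyloxy)phenyl]prop-2-en-1-one F3. Oxa-Michael ring closure through the one free phenol (NaOAc, EtOH, reflux) gives racemic 5,7-bis(methoxymethoxy)-8-prenyl-2-[4-(prenyloxy)phenyl]chroman-4-one F4, with prenyl necessarily at C8. Mild acid (HCl, MeOH, rt) gives racemic 5,7-dihydroxy-8-prenyl-2-[4-(prenyloxy)phenyl]chroman-4-one F5. Preparative HPLC on a chiral stationary phase (amylose tris(3,5-dimethylphenylcarbamate)) then separates 19 from its enantiomer.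

Step 7. The basic dianion may enolize the Weinreb amide and trigger β-elimination of the silyloxy group, or add too slowly to the amide, so that little diketone forms. The fallback sets out from 8 (with 12) and returns at 13. The amide 8 is reduced with iBu2AlH (THF, −78 °C) to (3S)-3-[(tert-butyldimethylsilyl)oxy]-3-[4-(prenyloxy)phenyl]propanal F6. This more electrophilic aldehyde is added to the dianion of 12 at −78 °C to give the aldol adduct 6-[(10S)-10-[(tert-butyldimethylsilyl)oxy]-8-hydroxy-2-methyl-6-oxo-10-[4-(prenyloxy)phenyl]dec-2-en-5-yl]-2,2-dimethyl-4H-1,3-dioxin-4-one F7 as a mixture of diastereomers. Oxidation with Dess–Martin periodinane (NaHCO3, CH2Cl2, 0 °C) then gives 13.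

Step 6. Poor site selectivity of the delocalized enolate (O-alkylation or double alkylation) may erode the supply of the mono-C-prenyl compound. The fallback sets out from 9 (with 2 and 10) and returns at 12, reversing the order of the two C–C bond formations so that each substituent enters at a singly activated position. The lithium dienolate of 9 (LiN(iPr)2, DMPU, THF, −78 °C) is γ-alkylated with 2 to give 2,2-dimethyl-6-(4-methylpent-3-en-1-yl)-4H-1,3-dioxin-4-one F8. Its dienolate (LiN(SiMe3)2, THF, −78 °C) is then γ-acetylated with 10 to give 12 directly.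

**Further compounds**

F1 | step 9 | 1-[2,4,6-trihydroxy-3-(3-methylbut-2-en-1-yl)phenyl]ethan-1-one | CC(=O)c1c(O)cc(O)c(CC=C(C)C)c1O
F2 | step 9 | 1-[2-hydroxy-4,6-bis(methoxymethoxy)-3-(3-methylbut-2-en-1-yl)phenyl]ethan-1-one | CC(=O)c1c(OCOC)cc(OCOC)c(CC=C(C)C)c1O
F3 | step 9 | (E)-1-[2-hydroxy-4,6-bis(methoxymethoxy)-3-(3-methylbut-2-en-1-yl)phenyl]-3-{4-[(3-methylbut-2-en-1-yl)oxy]phenyl}prop-2-en-1-one | CC(C)=CCOc1ccc(/C=C/C(=O)c2c(OCOC)cc(OCOC)c(CC=C(C)C)c2O)cc1
F4 | step 9 | racemic 5,7-bis(methoxymethoxy)-8-(3-methylbut-2-en-1-yl)-2-{4-[(3-methylbut-2-en-1-yl)oxy]phenyl}chroman-4-one | CC(C)=CCOc1ccc(C2CC(=O)c3c(OCOC)cc(OCOC)c(CC=C(C)C)c3O2)cc1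
F5 | step 9 | racemic 5,7-dihydroxy-8-(3-methylbut-2-en-1-yl)-2-{4-[(3-methylbut-2-en-1-yl)oxy]phenyl}chroman-4-one | CC(C)=CCOc1ccc(C2CC(=O)c3c(O)cc(O)c(CC=C(C)C)c3O2)cc1
F6 | step 7 | (3S)-3-[(tert-butyldimethylsilyl)oxy]-3-{4-[(3-methylbut-2-en-1-yl)oxy]phenyl}propanal | CC(C)=CCOc1ccc([C@@H](O[Si](C)(C)C(C)(C)C)CC=O)cc1
F7 | step 7 | 6-[(10S)-10-[(tert-butyldimethylsilyl)oxy]-8-hydroxy-2-methyl-6-oxo-10-{4-[(3-methylbut-2-en-1-yl)oxy]phenyl}dec-2-en-5-yl]-2,2-dimethyl-4H-1,3-dioxin-4-one | CC(C)=CCOc1ccc([C@@H](O[Si](C)(C)C(C)(C)C)CC(O)CC(=O)C(CC=C(C)C)C2=CC(=O)OC(C)(C)O2)cc1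
F8 | step 6 | 2,2-dimethyl-6-(4-methylpent-3-en-1-yl)-4H-1,3-dioxin-4-one | CC(C)=CCCC1=CC(=O)OC(C)(C)O1
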